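The data are simulated for substances that don't exist; scatter was added.

Start from 4.00: the ash run, at 10 °C, took 4.00 min to reach the 24% of single ring that the birch run, at 25 °C, held at 1.00 min. Call this ratio of times at equal single ring the clock factor, the shift factor of time–temperature superposition; it is a reading and carries the scatter.

| flask | starting material | protic impurity | temperature | remark | time |
|---|---|---|---|---|---|
| birch | 2 M | 0.20 M | 25 °C | the very flask that is asked about, followed so far |  |
| ash | 2 M | 0.20 M | 10 °C | run made earlier |  |
| flask | 2.0 M | 0.200 M | 25 °C |  | 8.0 min |

| run | time / min | single ring / % |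
|---|---|---|
| birch | 1.00 | 24 |
| birch | 2.00 | 34 |
| birch | 3.00 | 41 |
| birch | 4.00 | 48 |
| birch | 5.00 | 50 |
| ash | 2.00 | 15 |
| ash | 4.00 | 24 |
| ash | 6.00 | 26 |
| ash | 8.00 | 30 |
| ash | 10.0 | 36 |

(each reading ± 2 percentage points)

- single ring taken out counts as made

- midnight: at 8.0 min take out 90% of the single ring then present, then wait 8.0 min
- autumn: at 8.0 min raise the temperature by 15 K, then wait 8.0 min
- winter: change nothing and wait 8.0 min more

1. single ring, in percent of the starting material first charged, at 8.0 min
2. the remedy with the largest gain of single ring, or "none" below 2 percentage points (midnight / autumn / winter / none)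
3. single ring present, with what was taken out counted in, in percent of the starting material first charged, after autumn
4. single ring present, with what was taken out counted in, in percent of the starting material first charged, after winter

Use it as a bench rule: treat the cooler run as the warmer one on a slower clock. Test it at the far end of the ash run. Its last reading, 36% at 10.0 min, maps to 2.50 min of birch time, where the mean of the birch readings at 2.00 min and 3.00 min is 37.5%. The gap lies within the scatter, so the ash run reads as the birch curve seen earlier, with no lower plateau shown.

That 2.50 min is also the border, because no pair of readings lies past it. Autumn asks for 32.0 min of clock, which is 6.40 times the last birch time, so there the rule is a bet.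

My reckoning: birch gained 2 percentage points in its last minute, and holding that slope as a ceiling puts the flask at 8.0 min between 50% and 56.0%. Winter and midnight both get 8.0 min of clock, but autumn gets 32.0 min, so I choose autumn.

The forecast gives 54% now, 55% after winter and 67% after autumn, and picks midnight, on this ground: “The flattening occurs with much starting material apparently left, so I read it as a reversible closure”. We part on the choice.

The flask gives 50.3%, then 55.4% after winter and 64.1% after autumn. The gains are 5.1 points for midnight, 5.1 points for winter and 14 points for autumn, so the best remedy is autumn.

    starting material → single ring (k = 0.00700 s⁻¹, Ea = 74.0 kJ mol⁻¹)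
    2 starting material → open dimer (k = 0.00180 M⁻¹ s⁻¹, Ea = 78.0 kJ mol⁻¹)
    starting material + open dimer → open trimer (k = 0.00630 M⁻¹ s⁻¹, Ea = 51.0 kJ mol⁻¹)
    open dimer → ring dimer (k = 0.00460 s⁻¹, Ea = 86.0 kJ mol⁻¹)
    starting material + protic impurity → quenched substrate (k = 0.540 M⁻¹ s⁻¹, Ea = 48.0 kJ mol⁻¹)
    starting material ⇌ dormant form (K = 2.50, k = 0.00300 s⁻¹, Ea = 81.0 kJ mol⁻¹, ΔH = −12.0 kJ mol⁻¹)
    starting material → decomposition product (k = 4.60 × 10⁻⁶ s⁻¹, Ea = 107 kJ mol⁻¹)
    (constants at 25 °C)

Autumn's 40.0 min of clock brought 64.1%, and the unchanged flask holds 65.5% at 80.0 min. Carry the factor to the neighbouring flask at 0 °C: over 1.67 steps of 15 K it becomes 10.1, so the rule maps its 8.0 min to 0.794 min at 25 °C. The flask at 0.800 min held 21.4% of single ring and 43.9% of starting material. The neighbour lags that mapped time: at 8.0 min it holds less single ring, 15.8%, and more starting material, 57.3%.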